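## The problem

Compound 15 is a single tetrahydrofuran ring (O1, C2–C5) with a 4-hydroxy-3,5-dimethoxyphenyl group on C2 and on C5 and a hydroxymethyl group (C3a, C4a) on C3 and on C4. Nothing is fused to the ring, so the whole task lies in the substituents and their relative configuration. All four substituents sit on one face, which makes 15 a meso compound: absolute control is unnecessary and racemic intermediates suffice. The all-cis arrangement is, however, the most crowded diastereomer, so each centre must be set under kinetic control and never allowed to equilibrate afterwards. C2 and C5 are benzylic ether carbons para to a phenol; acid, or base acting through the phenoxide and a quinone methide, can open the C–O bond and invert them. The electron-rich rings and free phenols also do not tolerate oxidants, so the phenols stay benzylated until the end. A cis C4/C5 pair made first can shield one face of a planar C2=C3 unit and so dictate C2 and C3 together in one syn addition of hydrogen. The plan rests on the local pattern at C2 and C3: C2 is bonded to O1 and an aryl group and C3 carries the one-carbon arm C3a, which is what results when a hydroxyl adds to the aryl terminus of an alkyne and the other alkyne carbon is carbonylated.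

## Retrosynthesis

**15 from 14 (oxidation level of C3a).** No skeletal bond is cut: the C3a hydroxymethyl group is traced back to a methyl ester, giving triol ester 14. Keeping the ester until the last step leaves the carbonylation product untouched and keeps the C2=C3 alkene conjugated until it is hydrogenated. The forward reduction only has to be faster than epimerisation at C3, the one centre α to the carbonyl group.

**14 from 13 (C2–H and C3–H).** Removing the hydrogens at C2 and C3 and restoring benzyl groups on the phenols and the C4a oxygen gives the 4,5-dihydrofuran-3-carboxylate 13. Setting C2 and C3 one after the other would need two separate facial selections next to an epimerisable ester. The flat, tetrasubstituted enol ether lets the cis C4/C5 pair decide both at once. Compound 13 has two stereocentres instead of four. The forward hydrogenation must add to the face opposite the C4 and C5 substituents and spare the benzylic ring C–O bonds while cleaving three benzyl ethers.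

**13 from 12 (O1–C2 and C3–C3a, the key disconnection).** Cutting the ring oxygen from C2 and the ester carbon from C3 opens 13 to the acyclic homopropargylic alcohol 12. The neighbouring cuts are worse. Closing O1–C5 would form the ring by substitution at an ionisable benzylic centre, and closing C3–C4 or C4–C5 would create a stereocentre during cyclisation. Here both bonds form at sp carbons, away from C4 and C5, so the configuration of 12 is simply carried over. The precursor is a chain with two adjacent stereocentres and no ring. The forward step must close in the 5-endo mode at the aryl-bearing alkyne carbon and trap the vinylmetal by alkoxycarbonylation before it is protonated.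

**12 from 8 and 11 (C2–aryl).** The bond between the alkyne terminus and its aryl group is cut to give terminal alkynol 8 and aryl iodide 11. Carrying this aryl group through the allenylmetal chemistry would save two steps but would load a sensitive stannane with an electron-rich aryl group; attaching it afterwards keeps that reagent simple. The forward cross-coupling must tolerate the free benzylic hydroxyl.

**8 from 3 and 7 (C4–C5).** The bond between the carbinol carbon (C5) and the propargylic carbon (C4) is cut to give aldehyde 3 and allenylstannane 7. An aldol construction of the same bond would leave a carbonyl group that needs several more steps to become the alkyne. The allenylmetal brings the alkyne with it and sets both stereocentres in one operation. Both fragments have at most one stereogenic element. The forward addition must be syn-selective, which requires an open, Lewis-acid-promoted transition state; the cyclic transition states of allenylzinc or allenylboron reagents give the anti isomer.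

**7 from 6, 5 and 4 (C–Sn, then alkyne–carbinol C–C).** Stannane 7 is traced by an SN2′ disconnection of the C–Sn bond to propargylic mesylate 6 and alcohol 5. The alkyne–carbinol bond of 5 is then cut to give aldehyde 4 and an ethynyl Grignard reagent. The displacement must go with SN2′ regiochemistry, for which stannylcopper reagents are the standard choice.

**3 from 1 and 2; 11 from 10, 9 and 2 (aryl building blocks).** Aldehyde 3 is the benzyl ether of 1, made with 2. Iodide 11 is the benzyl ether of iodophenol 10, which comes from 9 by iodination para to the hydroxyl. The phenol must be iodinated before benzylation: only the phenoxide directs the electrophile para to oxygen, whereas the benzyl ether would be attacked ortho to a methoxy group.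

## Roads not taken

**Alternative 1:** Both aryl rings are disconnected completely.
- **Cut and key step.** The four stereocentres come from a rigid 7-oxanorbornene whose alkene is cleaved oxidatively, leaving the all-cis tetrahydrofuran bis(N-methoxy-N-methyl amide) A2 with C3a and C4a already present as benzyl ethers. The dianion of 3-(benzyloxy)pentane-2,4-dione A3 is acylated at its terminal carbon by each amide of A2. Each triketone then closes by aldol condensation and dehydration to a 4-benzyloxy-3,5-dihydroxyphenyl ring, giving tetraphenol A1. Fourfold O-methylation and hydrogenolysis would finish.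
- **Merits.** All four centres are fixed by a bicyclic template before any benzylic ether exists; the route is two-directional and needs no facial selection in a hydrogenation.
- **Weak points.** C2 and C5 of A2 are α to carbonyl groups throughout a strongly basic acylation and aldol sequence, and epimerisation to trans would relieve the all-cis strain. The bicyclic precursor would need both arms endo, whereas such cycloadducts normally form exo. Triketones can also close to pyranones. Two arenes that can be bought are built atom by atom, and four methylations are added.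
- **Comparison.** In stereochemical security of the ring this road is better than the chosen plan, whose hydrogenation and syn addition are open questions. The chosen plan sets against it the purchase of both aryl rings intact, a much shorter sequence, and no base-labile α-carbonyl centre at C2 or C5.

**Alternative 2:** The C2–aryl and C5–aryl bonds are cut, leaving the cis bis-acetal diol A5 and the triarylalane A6.
- **Key step.** On heating, each hydroxymethyl oxygen of A5 binds a diarylaluminium unit, the metal ionises the neighbouring acetal carbon, and an aryl group passes from aluminium to the oxocarbenium carbon on the face of the tether. This should give A4 all-cis; hydrogenolysis then gives 15.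
- **Merits.** It is by far the shortest road, it uses the symmetry of the target fully, both arms arrive at the right oxidation level, and the all-cis pattern follows from one cis diol.
- **Weak points.** Tethered aryl transfer from aluminium has relatives in C-glycoside chemistry, but here it must succeed twice on one small ring. After the first transfer the new electron-rich benzylic C–O bond is itself ionisable by the hot Lewis acid. Intermolecular delivery from excess A6 would give trans products. The two alkoxides may bridge one aluminium. Two of three aryl groups of A6 are wasted.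
- **Comparison.** In step economy this road is clearly better. The chosen plan sets against it that each of its steps belongs to an established reaction class and that its stereochemical argument (syn addition to the open face) has a simple steric basis.

**Alternative 3:** The O1–C5 and C2–C3 bonds are cut in a formal [3+2] sense, leading to the trans donor–acceptor cyclopropane A8 and aryl aldehyde A9.
- **Key step.** A Lewis acid opens A8 at its aryl-bearing carbon toward the aldehyde oxygen with inversion (O1–C5), and the malonate carbon adds to the activated aldehyde carbon (C2–C3). This gives A7 with the C2, C4 and C5 substituents cis.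
- **Merits.** It is convergent and catalytic, the 2,5-cis relationship is intrinsic to this annulation, and three centres and the ring form in one step.
- **Weak points.** C3 arrives as a geminal diester. One ester must be removed and the other left cis to both neighbours, yet dealkoxycarbonylation passes through an enolate and hot equilibrating conditions favour the trans isomer. The electron-rich donor aryl group favours full ionisation of the cyclopropane, which erodes the inversion that creates the 4,5-cis relationship; the pivalates temper this only partly.
- **Comparison.** This road reaches the ring in fewer steps, and its 2,5-cis control is more secure than the syn selectivity on which the chosen plan depends. The chosen plan sets against it that C2 and C3 are created together from a planar enol ether under kinetic control, the relationship this annulation leaves undefined.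

Key step: step 9

## Route

Remark on the chemistry: 15 is meso, so every chiral intermediate is made as a racemate. Compounds with a single stereogenic element are written without a descriptor; for compounds with two or more centres one enantiomer is drawn and rel-descriptors are given.

Step 1
Reactants: 1 syringaldehyde (4-hydroxy-3,5-dimethoxybenzaldehyde); 2 benzyl bromide
Product: 3 4-(benzyloxy)-3,5-dimethoxybenzaldehyde
Conditions: K2CO3, DMF, 60 °C
Reagents that add atoms: none
Why: Williamson ether synthesis; the acidic, hindered phenol is alkylated as its potassium salt by the reactive benzylic bromide, and the aldehyde is inert to carbonate.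

Step 2
Reactants: 4 benzyloxyacetaldehyde
Product: 5 1-(benzyloxy)but-3-yn-2-ol (racemic)
Conditions: HC≡CMgBr, THF, −78 to 0 °C; aqueous quench
Reagents that add atoms: ethynylmagnesium bromide, `C#C[Mg]Br`
Why: Grignard 1,2-addition of an alkynyl nucleophile to an unhindered aldehyde; the carbinol centre forms as a racemate, which is sufficient because the target is meso.

Step 3
Reactants: 5 1-(benzyloxy)but-3-yn-2-ol
Product: 6 1-(benzyloxy)but-3-yn-2-yl methanesulfonate (racemic)
Conditions: MsCl, Et3N, CH2Cl2, −78 to 0 °C
Reagents that add atoms: methanesulfonyl chloride, `CS(=O)(=O)Cl`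
Why: Sulfonylation of a secondary alcohol through the sulfene; the electron-withdrawing benzyloxymethyl group disfavours ionisation of the propargylic mesylate, which is worked up cold and used without purification.

Step 4
Reactants: 6 1-(benzyloxy)but-3-yn-2-yl methanesulfonate
Product: 7 tributyl[4-(benzyloxy)buta-1,2-dien-1-yl]stannane (racemic)
Conditions: Bu3SnH, LiN(i-Pr)2, THF, 0 °C; CuBr·SMe2, −78 °C; then 6, −78 °C
Reagents that add atoms: tributyltin hydride, `CCCC[SnH](CCCC)CCCC` (delivered as Bu3SnLi and then Bu3SnCu)
Why: SN2′ displacement of a propargylic mesylate by a stannylcopper reagent, the standard route to allenylstannanes; tin is delivered to the alkyne terminus anti to the leaving group, and the allene forms racemic from racemic 6.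

Step 5
Reactants: 3 4-(benzyloxy)-3,5-dimethoxybenzaldehyde; 7 tributyl[4-(benzyloxy)buta-1,2-dien-1-yl]stannane
Product: 8 rel-(1R,2R)-1-[4-(benzyloxy)-3,5-dimethoxyphenyl]-2-[(benzyloxy)methyl]but-3-yn-1-ol (syn, racemic)
Conditions: BF3·OEt2, CH2Cl2, −78 °C; cold aqueous quench
Reagents that add atoms: none
Why: Lewis-acid-promoted SE2′ addition of an allenylstannane to an aldehyde (propargylation): the carbon bearing the benzyloxymethyl group attacks the BF3-bound aldehyde anti to tin and the alkyne is released. The open, antiperiplanar transition state that keeps the aldehyde aryl group away from the benzyloxymethyl substituent should set both new stereocentres (C5 and C4 of the later ring) syn, in contrast to the anti outcome of cyclic allenylzinc or allenylboron transition states.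

Step 6
Reactants: 9 2,6-dimethoxyphenol
Product: 10 4-iodo-2,6-dimethoxyphenol
Conditions: NaI, NaOH, aq NaOCl, MeOH, 0 °C
Reagents that add atoms: sodium iodide, `[Na+].[I-]`
Why: Electrophilic aromatic iodination by hypoiodite generated in situ; the phenoxide directs to its para position, the site at which this phenol is formylated and brominated under basic conditions, and both ortho positions carry methoxy groups.

Step 7
Reactants: 10 4-iodo-2,6-dimethoxyphenol; 2 benzyl bromide
Product: 11 2-(benzyloxy)-5-iodo-1,3-dimethoxybenzene
Conditions: K2CO3, DMF, rt
Reagents that add atoms: none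
Why: Williamson ether synthesis of a phenoxide with a benzylic bromide; the aryl iodide is inert under these conditions.

Step 8
Reactants: 8 rel-(1R,2R)-1-[4-(benzyloxy)-3,5-dimethoxyphenyl]-2-[(benzyloxy)methyl]but-3-yn-1-ol; 11 2-(benzyloxy)-5-iodo-1,3-dimethoxybenzene
Product: 12 rel-(1R,2R)-1,4-bis[4-(benzyloxy)-3,5-dimethoxyphenyl]-2-[(benzyloxy)methyl]but-3-yn-1-ol (syn, racemic)
Conditions: PdCl2(PPh3)2 (3 mol %), CuI (5 mol %), Et3N, THF, rt to 40 °C
Reagents that add atoms: none
Why: Sonogashira coupling of a terminal alkyne with an aryl iodide; aryl iodides react near room temperature, where the free benzylic hydroxyl and both stereocentres are untouched.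

Step 9
Reactants: 12 rel-(1R,2R)-1,4-bis[4-(benzyloxy)-3,5-dimethoxyphenyl]-2-[(benzyloxy)methyl]but-3-yn-1-ol
Product: 13 methyl rel-(4R,5R)-2,5-bis[4-(benzyloxy)-3,5-dimethoxyphenyl]-4-[(benzyloxy)methyl]-4,5-dihydrofuran-3-carboxylate (4,5-cis, racemic)
Conditions: PdI2 (2 mol %), KI (20 mol %), CO–air 4:1 (40 atm), MeOH, 70 °C
Reagents that add atoms: carbon monoxide, `[C-]#[O+]`; methanol, `CO`
Why: PdI2, dissolved as K2PdI4, coordinates the alkyne of 12 and the hydroxyl attacks the aryl-bearing alkyne carbon anti to the metal, forming O1–C2 and a vinylpalladium iodide at C3. Carbon monoxide inserts into the vinyl–palladium bond and methanolysis of the acylpalladium releases ester 13 (C3–C3a), HI and zerovalent palladium, which oxygen and HI return to PdI2 by way of iodine. The closest known reaction type is the divalent-palladium-catalysed oxidative heterocyclisation–alkoxycarbonylation of alkynols (PdI2/KI with CO–air, or PdCl2(MeCN)2 with p-benzoquinone), which converts 3-yne-1,2-diols into furan-3-carboxylates and homopropargylic alcohols into 4,5-dihydrofuran-3-carboxylates. The one ring closes in the 5-endo-dig mode; the 4-exo alternative would give a strained oxetane and would place the developing positive charge away from the aryl group. No stereocentre is created, and C4 and C5 are spectators, so the cis relationship of 12 passes into 13 unchanged. The step needs carbonylative capture to outrun protodepalladation of the vinylpalladium, and oxypalladation to outrun methoxycarbonylpalladation of the triple bond; the internal, electron-rich aryl alkyne with a hydroxyl four atoms away, the excess iodide and the high CO pressure should secure both.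

Step 10
Reactants: 13 methyl rel-(4R,5R)-2,5-bis[4-(benzyloxy)-3,5-dimethoxyphenyl]-4-[(benzyloxy)methyl]-4,5-dihydrofuran-3-carboxylate
Product: 14 methyl rel-(2S,3R,4R,5R)-4-(hydroxymethyl)-2,5-bis(4-hydroxy-3,5-dimethoxyphenyl)oxolane-3-carboxylate (all-cis, racemic)
Conditions: H2 (5 bar), 10% Pd/C, EtOAc–MeOH 4:1, rt
Reagents that add atoms: none
Why: Heterogeneous syn hydrogenation of the tetrasubstituted enol ether with concurrent hydrogenolysis of the three benzyl ethers. The substrate should adsorb through the face of C2=C3 opposite the cis C5 aryl and C4 benzyloxymethyl groups, so both hydrogens arrive on that face and the new C2 and C3 centres place the aryl and ester groups cis to the existing pair.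

Step 11
Reactants: 14 methyl rel-(2S,3R,4R,5R)-4-(hydroxymethyl)-2,5-bis(4-hydroxy-3,5-dimethoxyphenyl)oxolane-3-carboxylate
Product: 15 [(2R,3R,4S,5S)-2,5-bis(4-hydroxy-3,5-dimethoxyphenyl)oxolane-3,4-diyl]dimethanol (meso, all-cis)
Conditions: LiAlH4, THF, 0 °C to rt; aqueous work-up at pH 5
Reagents that add atoms: none
Why: Hydride reduction of an ester with LiAlH4 after the three acidic hydroxyls have been converted into aluminates; ester reduction is faster than enolisation, so C3 should keep its configuration and the product is the meso target.

## Compound list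

```
1 | syringaldehyde (4-hydroxy-3,5-dimethoxybenzaldehyde) | COc1cc(C=O)cc(OC)c1O | starting material
2 | benzyl bromide | BrCc1ccccc1 | starting material
3 | 4-(benzyloxy)-3,5-dimethoxybenzaldehyde | COc1cc(C=O)cc(OC)c1OCc1ccccc1 | intermediate
4 | benzyloxyacetaldehyde | O=CCOCc1ccccc1 | starting material
5 | 1-(benzyloxy)but-3-yn-2-ol (racemic) | C#CC(O)COCc1ccccc1 | intermediate
6 | 1-(benzyloxy)but-3-yn-2-yl methanesulfonate (racemic) | C#CC(COCc1ccccc1)OS(C)(=O)=O | intermediate
7 | tributyl[4-(benzyloxy)buta-1,2-dien-1-yl]stannane (racemic) | CCCC[Sn](CCCC)(CCCC)C=C=CCOCc1ccccc1 | intermediate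
8 | rel-(1R,2R)-1-[4-(benzyloxy)-3,5-dimethoxyphenyl]-2-[(benzyloxy)methyl]but-3-yn-1-ol (syn, racemic, one enantiomer drawn) | O[C@@H](c1cc(OC)c(OCc2ccccc2)c(OC)c1)[C@@H](COCc1ccccc1)C#C | intermediate
9 | 2,6-dimethoxyphenol | COc1cccc(OC)c1O | starting material
10 | 4-iodo-2,6-dimethoxyphenol | COc1cc(I)cc(OC)c1O | intermediate
11 | 2-(benzyloxy)-5-iodo-1,3-dimethoxybenzene | COc1cc(I)cc(OC)c1OCc1ccccc1 | intermediate
12 | rel-(1R,2R)-1,4-bis[4-(benzyloxy)-3,5-dimethoxyphenyl]-2-[(benzyloxy)methyl]but-3-yn-1-ol (syn, racemic, one enantiomer drawn) | O[C@@H](c1cc(OC)c(OCc2ccccc2)c(OC)c1)[C@@H](COCc1ccccc1)C#Cc1cc(OC)c(OCc2ccccc2)c(OC)c1 | intermediate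
13 | methyl rel-(4R,5R)-2,5-bis[4-(benzyloxy)-3,5-dimethoxyphenyl]-4-[(benzyloxy)methyl]-4,5-dihydrofuran-3-carboxylate (4,5-cis, racemic, one enantiomer drawn) | COC(=O)C1=C(c2cc(OC)c(OCc3ccccc3)c(OC)c2)O[C@@H](c2cc(OC)c(OCc3ccccc3)c(OC)c2)[C@H]1COCc1ccccc1 | intermediate
14 | methyl rel-(2S,3R,4R,5R)-4-(hydroxymethyl)-2,5-bis(4-hydroxy-3,5-dimethoxyphenyl)oxolane-3-carboxylate (all-cis, racemic, one enantiomer drawn) | COC(=O)[C@H]1[C@@H](c2cc(OC)c(O)c(OC)c2)O[C@@H](c2cc(OC)c(O)c(OC)c2)[C@H]1CO | intermediate
15 | [(2R,3R,4S,5S)-2,5-bis(4-hydroxy-3,5-dimethoxyphenyl)oxolane-3,4-diyl]dimethanol (meso, all-cis) | COc1cc([C@H]2O[C@@H](c3cc(OC)c(O)c(OC)c3)[C@@H](CO)[C@H]2CO)cc(OC)c1O | target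
```

## Step count and least certain steps

Total step count: 11. Longest linear sequence: 8 steps (4 → 5 → 6 → 7 → 8 → 12 → 13 → 14 → 15, steps 2, 3, 4, 5, 8, 9, 10 and 11).

**Step 9 (key step).** Three processes threaten it. The HI formed may protonate the vinylpalladium before carbon monoxide inserts, giving cyclisation without carbonylation. Methoxycarbonylpalladation of the triple bond may compete with oxypalladation. In hot, slightly acidic methanol the electron-rich benzylic C–O bond at C5 may ionise, with loss of the cis relationship. Within the step, the first recourse is the PdCl2(MeCN)2/p-benzoquinone variant at room temperature and 1 atm of CO. The fallback splits the two bond formations over two flasks. Setting out from 12, 5-endo-dig iodocyclisation with I2 and NaHCO3 in MeCN at 0 °C should give rel-(2R,3R)-2,5-bis[4-(benzyloxy)-3,5-dimethoxyphenyl]-3-[(benzyloxy)methyl]-4-iodo-2,3-dihydrofuran F1. Methoxycarbonylation of this vinyl iodide (Pd(OAc)2, PPh3, CO, MeOH, Et3N, DMF, 60 °C; oxidative addition to zerovalent palladium, CO insertion, methanolysis) then comes back to the route at 13.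

**Step 5.** The flat aryl group of 3 may give too little discrimination between the syn and anti open transition states, and the electron-rich benzylic boron alkoxide may ionise before the quench. The fallback builds the same C4–C5 bond by a boron aldol reaction, whose cyclic transition state gives the syn isomer reliably with aromatic aldehydes. Setting out from 3:
- Oxazolidin-2-one is acylated with 3-(benzyloxy)propanoyl chloride to give 3-[3-(benzyloxy)propanoyl]-1,3-oxazolidin-2-one F2.
- Its Z-enolate (Bu2BOTf, i-Pr2NEt, CH2Cl2, −78 °C) adds to 3 to give the syn aldol adduct F3.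
- Silylation (TBSOTf, 2,6-lutidine) gives the silyl ether F4.
- LiBH4 removes the auxiliary to give the primary alcohol F5.
- Dess–Martin oxidation gives the aldehyde F6.
- Homologation with the Ohira–Bestmann reagent (dimethyl (1-diazo-2-oxopropyl)phosphonate, K2CO3, MeOH) gives the silyl-protected alkynol F7.
- Bu4NF removes the silyl group, and the sequence comes back to the route at 8.

**Step 10.** The tetrasubstituted, doubly conjugated enol ether may be saturated only slowly, so that forcing conditions bring hydrogenolysis of the benzylic ring C–O bonds. Facial selectivity may also erode once the freed C4 hydroxymethyl group anchors the substrate to the catalyst on the hindered face. The fallback separates alkene saturation from debenzylation. Setting out from 13: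
- Hydrogenation over Rh/Al2O3 (H2, EtOAc, rt), which spares benzyl ethers, should give the all-cis tribenzyl ester F8.
- LiAlH4 in THF at 0 °C reduces the ester to the tribenzyl alcohol F9 with no phenoxide present.
- Mild hydrogenolysis (H2 1 atm, 10% Pd/C, EtOAc) of the three benzyl ethers comes back to the route at 15.

**Step 11.** Once the phenols are deprotonated by the hydride, C3 may epimerise or the ring may open through a quinone methide, both of which relieve the all-cis strain. The polyaluminate may also precipitate and stall the reduction. The fallback masks the acidic hydroxyls first. Setting out from 14: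
- TBSCl and imidazole in DMF give the tris(silyl ether) F10.
- i-Bu2AlH in CH2Cl2 at −78 °C reduces the ester to the alcohol F11.
- HF·pyridine in THF removes the three silyl groups and comes back to the route at 15.

## Further compounds

```
F1 | step 9 | rel-(2R,3R)-2,5-bis[4-(benzyloxy)-3,5-dimethoxyphenyl]-3-[(benzyloxy)methyl]-4-iodo-2,3-dihydrofuran (2,3-cis, racemic) | IC1=C(c2cc(OC)c(OCc3ccccc3)c(OC)c2)O[C@@H](c2cc(OC)c(OCc3ccccc3)c(OC)c2)[C@H]1COCc1ccccc1
F2 | step 5 | 3-[3-(benzyloxy)propanoyl]-1,3-oxazolidin-2-one | O=C(CCOCc1ccccc1)N1CCOC1=O
F3 | step 5 | 3-{rel-(2R,3R)-3-[4-(benzyloxy)-3,5-dimethoxyphenyl]-2-[(benzyloxy)methyl]-3-hydroxypropanoyl}-1,3-oxazolidin-2-one (syn aldol adduct, racemic) | O[C@@H](c1cc(OC)c(OCc2ccccc2)c(OC)c1)[C@@H](COCc1ccccc1)C(=O)N1CCOC1=O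
F4 | step 5 | 3-{rel-(2R,3R)-3-[4-(benzyloxy)-3,5-dimethoxyphenyl]-2-[(benzyloxy)methyl]-3-[(tert-butyldimethylsilyl)oxy]propanoyl}-1,3-oxazolidin-2-one | CC(C)(C)[Si](C)(C)O[C@@H](c1cc(OC)c(OCc2ccccc2)c(OC)c1)[C@@H](COCc1ccccc1)C(=O)N1CCOC1=O
F5 | step 5 | rel-(2R,3R)-3-[4-(benzyloxy)-3,5-dimethoxyphenyl]-2-[(benzyloxy)methyl]-3-[(tert-butyldimethylsilyl)oxy]propan-1-ol | CC(C)(C)[Si](C)(C)O[C@@H](c1cc(OC)c(OCc2ccccc2)c(OC)c1)[C@@H](COCc1ccccc1)CO
F6 | step 5 | rel-(2R,3R)-3-[4-(benzyloxy)-3,5-dimethoxyphenyl]-2-[(benzyloxy)methyl]-3-[(tert-butyldimethylsilyl)oxy]propanal | CC(C)(C)[Si](C)(C)O[C@@H](c1cc(OC)c(OCc2ccccc2)c(OC)c1)[C@@H](COCc1ccccc1)C=O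
F7 | step 5 | tert-butyl({rel-(1R,2R)-1-[4-(benzyloxy)-3,5-dimethoxyphenyl]-2-[(benzyloxy)methyl]but-3-yn-1-yl}oxy)dimethylsilane | CC(C)(C)[Si](C)(C)O[C@@H](c1cc(OC)c(OCc2ccccc2)c(OC)c1)[C@@H](COCc1ccccc1)C#C
F8 | step 10 | methyl rel-(2S,3R,4R,5R)-2,5-bis[4-(benzyloxy)-3,5-dimethoxyphenyl]-4-[(benzyloxy)methyl]oxolane-3-carboxylate (all-cis) | COC(=O)[C@H]1[C@@H](c2cc(OC)c(OCc3ccccc3)c(OC)c2)O[C@@H](c2cc(OC)c(OCc3ccccc3)c(OC)c2)[C@H]1COCc1ccccc1
F9 | step 10 | {rel-(2S,3S,4R,5R)-2,5-bis[4-(benzyloxy)-3,5-dimethoxyphenyl]-4-[(benzyloxy)methyl]oxolan-3-yl}methanol (all-cis) | OC[C@H]1[C@@H](c2cc(OC)c(OCc3ccccc3)c(OC)c2)O[C@@H](c2cc(OC)c(OCc3ccccc3)c(OC)c2)[C@H]1COCc1ccccc1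
F10 | step 11 | methyl rel-(2S,3R,4R,5R)-4-{[(tert-butyldimethylsilyl)oxy]methyl}-2,5-bis{4-[(tert-butyldimethylsilyl)oxy]-3,5-dimethoxyphenyl}oxolane-3-carboxylate (all-cis) | COC(=O)[C@H]1[C@@H](c2cc(OC)c(O[Si](C)(C)C(C)(C)C)c(OC)c2)O[C@@H](c2cc(OC)c(O[Si](C)(C)C(C)(C)C)c(OC)c2)[C@H]1CO[Si](C)(C)C(C)(C)C
F11 | step 11 | (rel-(2S,3S,4R,5R)-4-{[(tert-butyldimethylsilyl)oxy]methyl}-2,5-bis{4-[(tert-butyldimethylsilyl)oxy]-3,5-dimethoxyphenyl}oxolan-3-yl)methanol (all-cis) | OC[C@H]1[C@@H](c2cc(OC)c(O[Si](C)(C)C(C)(C)C)c(OC)c2)O[C@@H](c2cc(OC)c(O[Si](C)(C)C(C)(C)C)c(OC)c2)[C@H]1CO[Si](C)(C)C(C)(C)C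
A1 | alternative 1 | all-cis 3,4-bis[(benzyloxy)methyl]-2,5-bis[4-(benzyloxy)-3,5-dihydroxyphenyl]oxolane | Oc1cc([C@H]2O[C@@H](c3cc(O)c(OCc4ccccc4)c(O)c3)[C@@H](COCc3ccccc3)[C@H]2COCc2ccccc2)cc(O)c1OCc1ccccc1
A2 | alternative 1 | all-cis 3,4-bis[(benzyloxy)methyl]-N2,N5-dimethoxy-N2,N5-dimethyloxolane-2,5-dicarboxamide | CON(C)C(=O)[C@H]1O[C@@H](C(=O)N(C)OC)[C@@H](COCc2ccccc2)[C@H]1COCc1ccccc1
A3 | alternative 1 | 3-(benzyloxy)pentane-2,4-dione | CC(=O)C(OCc1ccccc1)C(C)=O
A4 | alternative 2 | all-cis {2,5-bis[4-(benzyloxy)-3,5-dimethoxyphenyl]oxolane-3,4-diyl}dimethanol | COc1cc([C@H]2O[C@@H](c3cc(OC)c(OCc4ccccc4)c(OC)c3)[C@@H](CO)[C@H]2CO)cc(OC)c1OCc1ccccc1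
A5 | alternative 2 | cis-(2,5-dimethoxyoxolane-3,4-diyl)dimethanol (acetal centres as a mixture) | COC1OC(OC)[C@@H](CO)[C@H]1CO
A6 | alternative 2 | tris[4-(benzyloxy)-3,5-dimethoxyphenyl]alumane | COc1cc(cc(OC)c1OCc1ccccc1)[Al](c1cc(OC)c(OCc2ccccc2)c(OC)c1)c1cc(OC)c(OCc2ccccc2)c(OC)c1
A7 | alternative 3 | dimethyl 2,5-cis-4,5-cis-2,5-bis[3,5-dimethoxy-4-(pivaloyloxy)phenyl]-4-[(pivaloyloxy)methyl]oxolane-3,3-dicarboxylate | COc1cc([C@H]2O[C@@H](c3cc(OC)c(OC(=O)C(C)(C)C)c(OC)c3)[C@@H](COC(=O)C(C)(C)C)C2(C(=O)OC)C(=O)OC)cc(OC)c1OC(=O)C(C)(C)C
A8 | alternative 3 | dimethyl trans-2-[3,5-dimethoxy-4-(pivaloyloxy)phenyl]-3-[(pivaloyloxy)methyl]cyclopropane-1,1-dicarboxylate (racemic, one enantiomer drawn) | COC(=O)C1(C(=O)OC)[C@@H](c2cc(OC)c(OC(=O)C(C)(C)C)c(OC)c2)[C@@H]1COC(=O)C(C)(C)C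
A9 | alternative 3 | 4-formyl-2,6-dimethoxyphenyl pivalate | COc1cc(C=O)cc(OC)c1OC(=O)C(C)(C)C
```
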